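The benzene ring is built by cycloaddition, not brominated piecemeal. The key step exploits the C4(O)–C5(OH)–C6(Br) edge of the benzene ring: it is read as a 3-alkoxyfuran whose oxygen is destined to be the C5 hydroxyl, and C6(Br)–C1–CHO as a 3-bromopropiolate. A Diels–Alder reaction of 3-bromo-4-methoxyfuran with methyl 3-bromopropiolate forms C5–C6 and C1–C2. Acid then opens the oxygen bridge at C2–O and the ring aromatizes, so a single flask delivers the C1 carbon substituent, C3–Br, C4–O, C5–OH and C6–Br. Each precursor is one step from commercial material. Bromination at C2, ester-to-aldehyde adjustment and O-demethylation finish the route.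

Key step: step 3

Remark: ring carbons carry the locants of the target throughout (C1 bears the formyl carbon, C2, C3 and C6 bear Br, C4 and C5 bear oxygen). The furan locants C2–C5 of compound 2 coincide with these. The target is achiral and bicyclic intermediate 5 is racemic.

Step 1
Reactants: 1 3,4-dibromofuran
Product: 2 3-bromo-4-methoxyfuran
Conditions: NaOMe (1.1 equiv), CuBr (10 mol %), MeOH–NMP, 95 °C
Reagents that add atoms: sodium methoxide, [Na+].[O-]C
Why: Ullmann-type copper-catalysed C–O coupling of a heteroaryl bromide with methoxide, a standard entry to 3-methoxy furans and thiophenes; the first methoxy group makes the ring more electron-rich and slows the second substitution, so about one equivalent of NaOMe should stop at the monoether.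

Step 2
Reactants: 3 methyl propiolate
Product: 4 methyl 3-bromopropiolate
Conditions: NBS (1.1 equiv), AgNO3 (10 mol %), acetone, rt
Reagents that add atoms: N-bromosuccinimide, O=C1CCC(=O)N1Br
Why: Silver-catalysed electrophilic bromination of a terminal alkyne through its silver acetylide is the standard preparation of 3-bromopropiolates and leaves the ester untouched.

Step 3
Reactants: 2 3-bromo-4-methoxyfuran; 4 methyl 3-bromopropiolate
Product: 6 methyl 2,5-dibromo-3-hydroxy-4-methoxybenzoate, via oxanorbornadiene cycloadduct 5 (not isolated)
Conditions: PhMe, 50–70 °C; then BF3·OEt2 (20 mol %), CH2Cl2, −20 to 0 °C, anhydrous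
Reagents that add atoms: none
Why: A normal-demand Diels–Alder reaction joins the enol-ether-like furan 2 (HOMO) suprafacially to the electron-poor bromoynoate 4 (LUMO) to give oxanorbornadiene 5; BF3 then ionizes one bridgehead C–O bond, the cation loses the proton of the other bridgehead (directly or after a 1,2-hydride shift and enolization), and the ring aromatizes to phenol 6 with the former furan oxygen on C5. The closest known reactions are the cycloadditions of furans with methyl 3-bromopropiolate and the acid-induced isomerization of 7-oxanorbornadienes to phenols. The benzene ring, the only ring of the target, is closed by this intermolecular (4+2) cycloaddition, which forms C5–C6 and C1–C2 at once. The two bridgehead stereocentres of 5 arise as a racemic pair in the only relative configuration the bicycle allows and vanish on aromatization, so no stereocontrol is needed. The cycloaddition must be regioselective, and this is secured by pairing the largest HOMO coefficient, at furan C5 beside the methoxy-bearing carbon, with the largest LUMO coefficient, at the bromine-bearing β-carbon of the ynoate (the "para" orientation of a 2-donor diene). The bridge must also open in one direction, and this is secured because cleavage of C2–O gives an allyl cation that ends on the methoxy carbon C4 as an oxocarbenium ion, whereas cleavage of C5–O would leave the methoxy group on the central, non-stabilizing carbon and put charge on the ester-bearing carbon.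

Step 4
Reactants: 6 methyl 2,5-dibromo-3-hydroxy-4-methoxybenzoate
Product: 7 methyl 2,3,6-tribromo-5-hydroxy-4-methoxybenzoate
Conditions: Br2 (1.05 equiv), AcOH, rt
Reagents that add atoms: bromine, BrBr
Why: Electrophilic aromatic bromination; the only free ring position, C2, lies para to the C5 hydroxyl, which activates it enough for Br2 in acetic acid despite the two bromines and the ester.

Step 5
Reactants: 7 methyl 2,3,6-tribromo-5-hydroxy-4-methoxybenzoate
Product: 8 2,4,5-tribromo-3-(hydroxymethyl)-6-methoxyphenol
Conditions: i-Bu2AlH (3.5 equiv), CH2Cl2, −78 to 0 °C; aq. potassium sodium tartrate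
Reagents that add atoms: none
Why: Ester reduction with diisobutylaluminium hydride; one equivalent is consumed by the phenol, the Lewis-acidic aluminium activates the hindered ester for double hydride delivery to the benzylic alcohol, and aryl bromides are inert to this reagent at low temperature.

Step 6
Reactants: 8 2,4,5-tribromo-3-(hydroxymethyl)-6-methoxyphenol
Product: 9 2,3,6-tribromo-5-hydroxy-4-methoxybenzaldehyde
Conditions: activated MnO2 (10 equiv), CH2Cl2–EtOAc, rt
Reagents that add atoms: none
Why: Heterogeneous MnO2 oxidation is selective for benzylic alcohols and stops at the aldehyde, and the fully substituted, electron-poor phenol has no free ortho or para position for oxidative coupling.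

Step 7
Reactants: 9 2,3,6-tribromo-5-hydroxy-4-methoxybenzaldehyde
Product: 10 2,3,6-tribromo-4,5-dihydroxybenzaldehyde
Conditions: BBr3 (3 equiv), CH2Cl2, −78 °C to rt; then H2O
Reagents that add atoms: none
Why: Lewis-acid cleavage of an aryl methyl ether; BBr3 binds the methoxy oxygen, helped by the neighbouring phenol borate, bromide removes the methyl group by SN2 displacement, and aqueous work-up should release the catechol with the aldehyde intact.

Compound list
1 | 3,4-dibromofuran | Brc1cocc1Br | starting material
2 | 3-bromo-4-methoxyfuran | COc1cocc1Br | intermediate
3 | methyl propiolate (methyl prop-2-ynoate) | COC(=O)C#C | starting material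
4 | methyl 3-bromopropiolate (methyl 3-bromoprop-2-ynoate) | COC(=O)C#CBr | intermediate
5 | racemic methyl 3,6-dibromo-5-methoxy-7-oxabicyclo[2.2.1]hepta-2,5-diene-2-carboxylate (bridgehead CH carbons C1 and C4 joined by the oxygen bridge; the 1S,4S enantiomer is drawn) | COC(=O)C1=C(Br)[C@H]2O[C@@H]1C(Br)=C2OC | intermediate
6 | methyl 2,5-dibromo-3-hydroxy-4-methoxybenzoate | COC(=O)c1cc(Br)c(OC)c(O)c1Br | intermediate
7 | methyl 2,3,6-tribromo-5-hydroxy-4-methoxybenzoate | COC(=O)c1c(Br)c(Br)c(OC)c(O)c1Br | intermediate
8 | 2,4,5-tribromo-3-(hydroxymethyl)-6-methoxyphenol | OCc1c(Br)c(Br)c(OC)c(O)c1Br | intermediate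
9 | 2,3,6-tribromo-5-hydroxy-4-methoxybenzaldehyde | O=Cc1c(Br)c(Br)c(OC)c(O)c1Br | intermediate
10 | 2,3,6-tribromo-4,5-dihydroxybenzaldehyde | O=Cc1c(Br)c(Br)c(O)c(O)c1Br | target

Total step count: 7. Longest linear sequence: 6 steps (1 → 2 → 6 → 7 → 8 → 9 → 10, or equally 3 → 4 → 6 → 10).

Steps most likely to fail

Risk 1, step 3. The cycloaddition may be outrun by conjugate addition of furan C5 to the bromoalkyne, by bromine transfer or by polymerization of the electron-rich furan. The enol ether of the cycloadduct may also be hydrolysed before the bridge opens. The fallback sets out from furan 2 and methyl propiolate 3, an unbrominated, less hindered dienophile with no transferable halogen. Heating the two in PhMe should give racemic methyl 6-bromo-5-methoxy-7-oxabicyclo[2.2.1]hepta-2,5-diene-2-carboxylate F1 (the 1S,4R enantiomer is drawn), with the same regiochemical preference. Treating it in the same flask with BF3·OEt2 should give methyl 3-bromo-5-hydroxy-4-methoxybenzoate F2. Br2 (2.1 equiv) in AcOH should then brominate both open positions, C6 ortho and C2 para to the hydroxyl, and the fallback comes back to the route at compound 7. C6–Br is thus made by electrophilic aromatic substitution instead of being carried on the alkyne, and step 2 is no longer needed.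

Risk 2, step 1. Mono-selectivity may be lost through a second methoxylation, bromine may be lost reductively, and the volatile ether may be lost on isolation. The fallback sets out from compound 1. Bromine–lithium exchange with n-BuLi (1.0 equiv, Et2O, −78 °C) and trapping with 2-isopropoxy-4,4,5,5-tetramethyl-1,3,2-dioxaborolane should give 2-(4-bromofuran-3-yl)-4,4,5,5-tetramethyl-1,3,2-dioxaborolane F3. A Chan–Lam etherification (Cu(OAc)2, DMAP, MeOH, O2, 4 Å molecular sieves) should then turn the C–B bond into C–OMe without touching the remaining bromide, and the fallback comes back to the route at compound 2.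

Risk 3, step 5. Hydride delivery to the ester flanked by two ortho bromines may be incomplete once the aluminium phenoxide has formed, leaving mixtures of ester, aldehyde and alcohol. The fallback sets out from compound 6 and reduces before the last bromination, when only one ortho bromine shields the ester. Diisobutylaluminium hydride should give 2,5-dibromo-3-(hydroxymethyl)-6-methoxyphenol F4. MnO2 should oxidize it to 2,5-dibromo-3-hydroxy-4-methoxybenzaldehyde F5. Br2 in AcOH should then brominate the one free position, para to the hydroxyl, and the fallback comes back to the route at compound 9.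

Further compounds
F1 | step 3 | racemic methyl 6-bromo-5-methoxy-7-oxabicyclo[2.2.1]hepta-2,5-diene-2-carboxylate (1S,4R enantiomer drawn) | COC(=O)C1=C[C@H]2O[C@@H]1C(Br)=C2OC
F2 | step 3 | methyl 3-bromo-5-hydroxy-4-methoxybenzoate | COC(=O)c1cc(O)c(OC)c(Br)c1
F3 | step 1 | 2-(4-bromofuran-3-yl)-4,4,5,5-tetramethyl-1,3,2-dioxaborolane | CC1(C)OB(OC1(C)C)c1cocc1Br
F4 | step 5 | 2,5-dibromo-3-(hydroxymethyl)-6-methoxyphenol | OCc1cc(Br)c(OC)c(O)c1Br
F5 | step 5 | 2,5-dibromo-3-hydroxy-4-methoxybenzaldehyde | O=Cc1cc(Br)c(OC)c(O)c1Br
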